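**Assumption:** the SMILES is read as the threo (1R,2R) isomer (7R,8R in neolignan numbering); compounds 1, 2 and 5 (0.5 M in THF) are bought. The route is a paper design and has not been run.

## Retrosynthetic overview
1. No ring is formed; both arenes are bought intact.
2. C7–OAc: acetylation of the threo alcohol 7 (retention).
3. C7 stereocentre: catalyst-controlled asymmetric transfer hydrogenation of aryl ketone 6, with C8 already in place.
4. C7–aryl bond: aryl Grignard 5 plus Weinreb amide 4.
5. C8–O(aryl) bond: Mitsunobu coupling of phenol 1 with ethyl (S)-lactate 2; inversion gives 8R.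

## Route

Step 1
Reactants: 1 4-allyl-2,6-dimethoxyphenol; 2 ethyl (S)-lactate
Product: 3 ethyl (2R)-2-(4-allyl-2,6-dimethoxyphenoxy)propanoate
Conditions: PPh3, DIAD, THF, 0 °C → rt
Reagents that add atoms: none
Why: Mitsunobu etherification, in which the phenol (pKa about 10) displaces the phosphonium-activated lactate oxygen by SN2 with clean inversion, turning the (S)-lactate centre into the 8R aryl ether centre of the target.

Step 2
Reactants: 3 ethyl (2R)-2-(4-allyl-2,6-dimethoxyphenoxy)propanoate
Product: 4 (2R)-2-(4-allyl-2,6-dimethoxyphenoxy)-N-methoxy-N-methylpropanamide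
Conditions: MeNH(OMe)·HCl (1.5 eq), i-PrMgCl (3.0 eq), THF, −20 → −5 °C; then cold 1 M HCl
Reagents that add atoms: N,O-dimethylhydroxylamine hydrochloride, CNOC.Cl
Why: Weinreb amide formation by aminolysis of the ester with the chloromagnesium amide made in the flask, fast enough below 0 °C that the α-aryloxy stereocentre is not enolised.

Step 3
Reactants: 4 (2R)-2-(4-allyl-2,6-dimethoxyphenoxy)-N-methoxy-N-methylpropanamide; 5 3,4,5-trimethoxyphenylmagnesium bromide
Product: 6 (2R)-2-(4-allyl-2,6-dimethoxyphenoxy)-1-(3,4,5-trimethoxyphenyl)propan-1-one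
Conditions: 5 (1.5 eq), THF, −20 → 0 °C; then cold 1 M HCl
Reagents that add atoms: none
Why: Weinreb ketone synthesis, in which the magnesium-chelated tetrahedral adduct survives until the quench, so there is no over-addition and the ketone is never exposed to the basic Grignard reagent, leaving C8 untouched.

Step 4
Reactants: 6 (2R)-2-(4-allyl-2,6-dimethoxyphenoxy)-1-(3,4,5-trimethoxyphenyl)propan-1-one
Product: 7 (1R,2R)-2-(4-allyl-2,6-dimethoxyphenoxy)-1-(3,4,5-trimethoxyphenyl)propan-1-ol (threo)
Conditions: RuCl[(S,S)-TsDPEN](p-cymene) (1 mol %), HCO2H/Et3N (5:2), EtOAc, 30 °C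
Reagents that add atoms: none
Why: Noyori–Ikariya asymmetric transfer hydrogenation, in which the (S,S) catalyst delivers hydride to the aryl ketone face that gives 7R (the same spatial sense as (S)-1-phenylethanol from acetophenone, with the CIP label changed because C8 outranks the aryl group), a sense that coincides with the non-chelated Felkin–Anh preference of the 8R ketone, while the weakly acidic medium leaves C8 and the allyl group alone.

Step 5
Reactants: 7 (1R,2R)-2-(4-allyl-2,6-dimethoxyphenoxy)-1-(3,4,5-trimethoxyphenyl)propan-1-ol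
Product: 8 (1R,2R)-2-(4-allyl-2,6-dimethoxyphenoxy)-1-(3,4,5-trimethoxyphenyl)propyl acetate (target)
Conditions: Ac2O, pyridine, DMAP (cat.), CH2Cl2, rt
Reagents that add atoms: acetic anhydride, CC(=O)OC(C)=O
Why: DMAP-catalysed O-acylation of the secondary benzylic alcohol, which breaks no bond at C7 and so retains both stereocentres.

## Compound list
1 | 4-allyl-2,6-dimethoxyphenol (methoxyeugenol) | C=CCc1cc(OC)c(O)c(OC)c1 | starting material
2 | ethyl (S)-lactate | CCOC(=O)[C@H](C)O | starting material
3 | ethyl (2R)-2-(4-allyl-2,6-dimethoxyphenoxy)propanoate | C=CCc1cc(OC)c(O[C@H](C)C(=O)OCC)c(OC)c1 | intermediate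
4 | (2R)-2-(4-allyl-2,6-dimethoxyphenoxy)-N-methoxy-N-methylpropanamide | C=CCc1cc(OC)c(O[C@H](C)C(=O)N(C)OC)c(OC)c1 | intermediate
5 | 3,4,5-trimethoxyphenylmagnesium bromide | COc1cc([Mg]Br)cc(OC)c1OC | starting material
6 | (2R)-2-(4-allyl-2,6-dimethoxyphenoxy)-1-(3,4,5-trimethoxyphenyl)propan-1-one | C=CCc1cc(OC)c(O[C@H](C)C(=O)c2cc(OC)c(OC)c(OC)c2)c(OC)c1 | intermediate
7 | (1R,2R)-2-(4-allyl-2,6-dimethoxyphenoxy)-1-(3,4,5-trimethoxyphenyl)propan-1-ol (threo) | C=CCc1cc(OC)c(O[C@H](C)[C@H](O)c2cc(OC)c(OC)c(OC)c2)c(OC)c1 | intermediate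
8 | (1R,2R)-2-(4-allyl-2,6-dimethoxyphenoxy)-1-(3,4,5-trimethoxyphenyl)propyl acetate | C=CCc1cc(OC)c(O[C@H](C)[C@H](OC(C)=O)c2cc(OC)c(OC)c(OC)c2)c(OC)c1 | target

## Count and risks
Total step count: 5. Longest linear sequence: 5 steps (1/2 → 3 → 4 → 6 → 7 → 8).

**Step 4 (most likely to fail).** The catalyst may not fully override the substrate, giving an erythro/threo mixture at C7. The fallback sets out from 6 and comes back to the route at 8, bypassing 7. Ketone 6 is reduced under chelation control with Zn(BH4)2 in Et2O at −20 °C (Cram-chelate delivery from the hydrogen side) to the erythro alcohol (1S,2R)-2-(4-allyl-2,6-dimethoxyphenoxy)-1-(3,4,5-trimethoxyphenyl)propan-1-ol F1. F1 is then esterified with AcOH, PPh3 and DIAD in toluene at 0 °C, a Mitsunobu reaction that inverts C7 and gives acetate 8 directly.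

**Step 1.** The di-ortho-substituted phenol may couple slowly under Mitsunobu conditions. The fallback sets out from 2 and comes back at 3. Ethyl (S)-lactate 2 is sulfonylated with TsCl, Et3N and catalytic DMAP in CH2Cl2 to ethyl (2S)-2-(tosyloxy)propanoate F2. F2 is displaced by the potassium phenoxide of 1 (K2CO3, MeCN, 60 °C) in a Williamson-type SN2 reaction with inversion, giving 3.

**Step 3.** The electron-rich aryl Grignard may enolise the amide (eroding C8) or add sluggishly. The fallback sets out from 4 and comes back at 6. Amide 4 is reduced with DIBAL-H in THF at −78 °C to (2R)-2-(4-allyl-2,6-dimethoxyphenoxy)propanal F3, which is treated at once with 5 at −78 °C. This gives (2R)-2-(4-allyl-2,6-dimethoxyphenoxy)-1-(3,4,5-trimethoxyphenyl)propan-1-ol F4 as a mixture of C1 epimers, whose ratio does not matter. F4 is oxidised with Dess–Martin periodinane (NaHCO3, CH2Cl2, rt) to ketone 6.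

## Further compounds
F1 | step 4 | (1S,2R)-2-(4-allyl-2,6-dimethoxyphenoxy)-1-(3,4,5-trimethoxyphenyl)propan-1-ol (erythro) | C=CCc1cc(OC)c(O[C@H](C)[C@@H](O)c2cc(OC)c(OC)c(OC)c2)c(OC)c1
F2 | step 1 | ethyl (2S)-2-(tosyloxy)propanoate | CCOC(=O)[C@H](C)OS(=O)(=O)c1ccc(C)cc1
F3 | step 3 | (2R)-2-(4-allyl-2,6-dimethoxyphenoxy)propanal | C=CCc1cc(OC)c(O[C@H](C)C=O)c(OC)c1
F4 | step 3 | (2R)-2-(4-allyl-2,6-dimethoxyphenoxy)-1-(3,4,5-trimethoxyphenyl)propan-1-ol, mixture of C1 epimers | C=CCc1cc(OC)c(O[C@H](C)C(O)c2cc(OC)c(OC)c(OC)c2)c(OC)c1
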